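**Retrosynthetic overview**
1. Esters: the O2 angelate goes on last, onto the only free secondary hydroxyl. The O6 anisate is put on in the flask in which C6 is made.
2. Ring B (seven-membered): ring-closing metathesis forms C8=C9 from the allyl group on C1 and a methallyl carbinol. C6–C7 comes from chelation-controlled methallyl Grignard addition to a cyclopentanecarbaldehyde.
3. Ring A (five-membered): the C4–C5 bond and both stereocentres come from an isothiourea-catalysed aldol-lactonisation of an acyclic 6-oxo acid.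
4. C1 comes from anti conjugate methylation of a 4-allylbutenolide template. C2, the first stereocentre, comes from a new amine-catalysed aldol–lactonisation of 4-allyl-5-hydroxybutenolide (from pent-4-enal and glyoxylic acid) and 3-methylbutan-2-one.
5. Order of rings: temporary butenolide/lactone (opened again), then ring A (carrying a temporary β-lactone), then ring B.

Assumption: atom labels follow daucane numbering (C1 quaternary fusion carbon, C2 angelate carbinol, C3 CH2, C4 tertiary carbinol, C5 fusion CH, C6 anisate carbinol, C8=C9 alkene); glyoxylic acid is weighed as its monohydrate and drawn anhydrous; 3 is drawn as the cyclic pseudo-acid, whose hemiacetal carbon is configurationally labile and carries no descriptor.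

**Step 1**
Reactants: 1 pent-4-enal; 2 glyoxylic acid
Product: 3 4-allyl-5-hydroxyfuran-2(5H)-one
Conditions: morpholine·HCl, dioxane/H2O, 90 °C
Reagents that add atoms: none
Why: Amine-salt-mediated crossed aldol condensation (enamine addition to the glyoxylic aldehyde, then dehydration) gives the (Z)-formylacrylic acid, which closes to the pseudo-acid, and ring–chain tautomerism keeps its hemiacetal carbon labile so no fixed stereocentre exists yet.

**Step 2**
Reactants: 3 4-allyl-5-hydroxyfuran-2(5H)-one; 4 3-methylbutan-2-one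
Product: 7 (R)-4-allyl-5-(3-methyl-2-oxobutyl)furan-2(5H)-one, via open-chain formyl acid 5 (not isolated), via aldol hydroxy acid 6 (not isolated)
Conditions: (S)-N-[(S)-1-hydroxy-4-methyl-1,1-diphenylpentan-2-yl]pyrrolidine-2-carboxamide (10 mol %), 4 (10 equiv), CH2Cl2, −20 °C
Reagents that add atoms: none
Why: Proposed new method: amine-catalysed enantioselective aldol–lactonisation of a γ-hydroxybutenolide, in which ring–chain tautomerism releases the achiral formyl acid 5, the L-prolinamide forms the less substituted enamine of 4 and, holding the formyl oxygen by its amide N–H and carbinol O–H, attacks the Re face (Houk–List-type transition state) to give (R)-6, whose (Z)-hydroxy acid lactonises at once, making the 1,2-addition irreversible and draining it ahead of Michael addition; the closest known reaction type is the prolinamide-catalysed aldol–lactonisation of 2-formylbenzoates to 3-substituted phthalides.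

**Step 3**
Reactants: 7 (R)-4-allyl-5-(3-methyl-2-oxobutyl)furan-2(5H)-one
Product: 9 (4R,5R)-4-allyl-4-methyl-5-(3-methyl-2-oxobutyl)dihydrofuran-2(3H)-one, via silyl ketene acetal 8 (not isolated)
Conditions: Me2CuLi (from MeLi + CuI), TMSCl, Et2O/THF, −78 → −30 °C; then 1 M HCl, THF, 0 °C
Reagents that add atoms: lithium dimethylcuprate, [Li+].C[Cu-]C
Why: Chlorosilane-accelerated organocuprate conjugate addition, in which the cuprate approaches the butenolide face anti to the C2 side chain, so the new methyl is trans to that chain and the quaternary C1 is (R), and the ketene acetal 8 is hydrolysed on work-up.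

**Step 4**
Reactants: 9 (4R,5R)-4-allyl-4-methyl-5-(3-methyl-2-oxobutyl)dihydrofuran-2(3H)-one
Product: 12 (3R,4R)-3-allyl-4-[(tert-butyldimethylsilyl)oxy]-3,7-dimethyl-6-oxooctanoic acid, via lithium hydroxy carboxylate 10 (not isolated), via bis-silyl derivative 11 (not isolated)
Conditions: LiOH, THF/H2O, 0 °C, evaporate; TBSOTf, 2,6-lutidine, CH2Cl2, 0 °C; then AcOH/THF/H2O, rt
Reagents that add atoms: lithium hydroxide, [Li+].[OH-]; tert-butyldimethylsilyl trifluoromethanesulfonate, CC(C)(C)[Si](C)(C)OS(=O)(=O)C(F)(F)F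
Why: Cold, short saponification opens the lactone to the carboxylate, which is never acidified and so cannot relactonise, exhaustive silylation caps O2, and selective hydrolysis of the labile silyl ester frees the acid without touching a stereocentre.

**Step 5**
Reactants: 12 (3R,4R)-3-allyl-4-[(tert-butyldimethylsilyl)oxy]-3,7-dimethyl-6-oxooctanoic acid
Product: 14 (1R,2R,3R,5R)-2-allyl-3-[(tert-butyldimethylsilyl)oxy]-2-methyl-5-(propan-2-yl)-6-oxabicyclo[3.2.0]heptan-7-one, via tosyl mixed anhydride 13 (not isolated)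
Conditions: (R)-HBTM [(R)-2-phenyl-3,4-dihydro-2H-benzo[4,5]thiazolo[3,2-a]pyrimidine] (20 mol %), TsCl, LiCl, iPr2NEt, CH2Cl2, rt, slow addition of 12
Reagents that add atoms: none
Why: Nucleophile-catalysed aldol-lactonisation, in which 13 acylates the isothiourea, deprotonation gives the O···S-locked (Z)-ammonium enolate, its face anti to the catalyst phenyl group adds to the LiCl-activated isopropyl ketone, and only the aldolate with O4 cis to C6 can close to the β-lactone (freeing the catalyst and making the hindered aldol irreversible), so C5 is set by the catalyst and C4 by the cis fusion, with the isopropyl group turned away from the silyloxy group.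

**Step 6**
Reactants: 14 (1R,2R,3R,5R)-2-allyl-3-[(tert-butyldimethylsilyl)oxy]-2-methyl-5-(propan-2-yl)-6-oxabicyclo[3.2.0]heptan-7-one
Product: 15 (1R,2S,3R,4R)-3-allyl-4-[(tert-butyldimethylsilyl)oxy]-2-(hydroxymethyl)-3-methyl-1-(propan-2-yl)cyclopentan-1-ol
Conditions: iBu2AlH (3 equiv), CH2Cl2, −78 → 0 °C; aq KNaC4H4O6
Reagents that add atoms: none
Why: Hydride reduction of the strained β-lactone (acyl C–O cleavage, then aldehyde reduction) gives the 1,3-diol without touching the silyl ether, the terminal alkene or any stereocentre.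

**Step 7**
Reactants: 15 (1R,2S,3R,4R)-3-allyl-4-[(tert-butyldimethylsilyl)oxy]-2-(hydroxymethyl)-3-methyl-1-(propan-2-yl)cyclopentan-1-ol
Product: 16 (1R,2R,3R,5R)-2-allyl-3-[(tert-butyldimethylsilyl)oxy]-5-hydroxy-2-methyl-5-(propan-2-yl)cyclopentane-1-carbaldehyde
Conditions: TEMPO (10 mol %), PhI(OAc)2, CH2Cl2, rt
Reagents that add atoms: none
Why: Oxoammonium (TEMPO) oxidation takes only the primary alcohol because the other free hydroxyl is tertiary, and the nearly neutral medium avoids retro-aldol cleavage and epimerisation at C5.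

**Step 8**
Reactants: 16 (1R,2R,3R,5R)-2-allyl-3-[(tert-butyldimethylsilyl)oxy]-5-hydroxy-2-methyl-5-(propan-2-yl)cyclopentane-1-carbaldehyde; 17 2-methylallylmagnesium chloride; 18 4-methoxybenzoyl chloride
Product: 20 (1S)-1-[(1S,2R,3R,5R)-2-allyl-3-[(tert-butyldimethylsilyl)oxy]-5-hydroxy-2-methyl-5-(propan-2-yl)cyclopentyl]-3-methylbut-3-en-1-yl 4-methoxybenzoate, via bis(chloromagnesium) alkoxide 19 (not isolated)
Conditions: 17 (2.2 equiv), THF, −78 °C; then 18, −78 → 0 °C; aq NH4Cl
Reagents that add atoms: none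
Why: Grignard addition under 1,3-chelation control, in which the first equivalent makes the C4 magnesium alkoxide that ties the formyl oxygen into a six-membered chelate cis-fused to the ring, the second adds to the face away from the chelate to give (6S), and the less hindered secondary alkoxide of 19 is then acylated by 18 in the same flask while the tertiary one is not.

**Step 9**
Reactants: 20 (1S)-1-[(1S,2R,3R,5R)-2-allyl-3-[(tert-butyldimethylsilyl)oxy]-5-hydroxy-2-methyl-5-(propan-2-yl)cyclopentyl]-3-methylbut-3-en-1-yl 4-methoxybenzoate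
Product: 21 (1R,3R,3aS,4S,8aR)-1-[(tert-butyldimethylsilyl)oxy]-3-hydroxy-6,8a-dimethyl-3-(propan-2-yl)-1,2,3,3a,4,5,8,8a-octahydroazulen-4-yl 4-methoxybenzoate
Conditions: second-generation Grubbs catalyst (H2IMes)(PCy3)Cl2Ru=CHPh (5 mol %), CH2Cl2 (2 mM), reflux
Reagents that add atoms: none
Why: Ring-closing metathesis of a monosubstituted and a 1,1-disubstituted alkene closes the trans-fused cycloheptene and fixes the trisubstituted C8=C9 position unambiguously, while the ester, silyl ether and tertiary alcohol are inert to the ruthenium carbene.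

**Step 10**
Reactants: 21 (1R,3R,3aS,4S,8aR)-1-[(tert-butyldimethylsilyl)oxy]-3-hydroxy-6,8a-dimethyl-3-(propan-2-yl)-1,2,3,3a,4,5,8,8a-octahydroazulen-4-yl 4-methoxybenzoate
Product: 22 (1R,3R,3aS,4S,8aR)-1,3-dihydroxy-6,8a-dimethyl-3-(propan-2-yl)-1,2,3,3a,4,5,8,8a-octahydroazulen-4-yl 4-methoxybenzoate
Conditions: HF·pyridine, pyridine/THF, 0 °C → rt
Reagents that add atoms: none
Why: Fluoride-induced Si–O cleavage in a buffered, mildly acidic medium frees the C2 hydroxyl without the anisoyl migration or elimination that a basic fluoride source could cause.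

**Step 11**
Reactants: 22 (1R,3R,3aS,4S,8aR)-1,3-dihydroxy-6,8a-dimethyl-3-(propan-2-yl)-1,2,3,3a,4,5,8,8a-octahydroazulen-4-yl 4-methoxybenzoate; 23 angelic acid [(Z)-2-methylbut-2-enoic acid]
Product: 25 (1R,3R,3aS,4S,8aR)-3-hydroxy-4-[(4-methoxybenzoyl)oxy]-6,8a-dimethyl-3-(propan-2-yl)-1,2,3,3a,4,5,8,8a-octahydroazulen-1-yl (2Z)-2-methylbut-2-enoate, via angelic trichlorobenzoic anhydride 24 (not isolated)
Conditions: 2,4,6-Cl3C6H2COCl, Et3N, toluene, rt; then 22, toluene, 80 °C
Reagents that add atoms: none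
Why: Yamaguchi-type mixed-anhydride esterification run without a nucleophilic pyridine catalyst, so no reversible conjugate addition can turn the (Z)-angelate into the (E)-tiglate, the alcohol attacks the less hindered angeloyl carbonyl of 24, and only the secondary C2 hydroxyl reacts because the other free hydroxyl is tertiary.

**Compound list**
1 | pent-4-enal | C=CCCC=O | starting material
2 | glyoxylic acid | O=CC(=O)O | starting material
3 | 4-allyl-5-hydroxyfuran-2(5H)-one | C=CCC1=CC(=O)OC1O | intermediate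
4 | 3-methylbutan-2-one | CC(=O)C(C)C | starting material
5 | (2Z)-3-formylhexa-2,5-dienoic acid | OC(=O)/C=C(/CC=C)C=O | intermediate
6 | (2Z,4R)-4-hydroxy-7-methyl-6-oxo-3-(prop-2-en-1-yl)oct-2-enoic acid | OC(=O)/C=C(/CC=C)[C@H](O)CC(=O)C(C)C | intermediate
7 | (R)-4-allyl-5-(3-methyl-2-oxobutyl)furan-2(5H)-one | O=C1C=C(CC=C)[C@@H](CC(=O)C(C)C)O1 | intermediate
8 | 1-[(2R,3R)-3-allyl-3-methyl-5-(trimethylsilyloxy)-2,3-dihydrofuran-2-yl]-3-methylbutan-2-one | C[Si](C)(C)OC1=C[C@@](C)(CC=C)[C@@H](CC(=O)C(C)C)O1 | intermediate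
9 | (4R,5R)-4-allyl-4-methyl-5-(3-methyl-2-oxobutyl)dihydrofuran-2(3H)-one | O=C1C[C@@](C)(CC=C)[C@@H](CC(=O)C(C)C)O1 | intermediate
10 | lithium (3R,4R)-3-allyl-4-hydroxy-3,7-dimethyl-6-oxooctanoate | [Li+].[O-]C(=O)C[C@@](C)(CC=C)[C@H](O)CC(=O)C(C)C | intermediate
11 | tert-butyldimethylsilyl (3R,4R)-3-allyl-4-[(tert-butyldimethylsilyl)oxy]-3,7-dimethyl-6-oxooctanoate | CC(C)(C)[Si](C)(C)OC(=O)C[C@@](C)(CC=C)[C@H](O[Si](C)(C)C(C)(C)C)CC(=O)C(C)C | intermediate
12 | (3R,4R)-3-allyl-4-[(tert-butyldimethylsilyl)oxy]-3,7-dimethyl-6-oxooctanoic acid | OC(=O)C[C@@](C)(CC=C)[C@H](O[Si](C)(C)C(C)(C)C)CC(=O)C(C)C | intermediate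
13 | (3R,4R)-3-allyl-4-[(tert-butyldimethylsilyl)oxy]-3,7-dimethyl-6-oxooctanoic 4-methylbenzenesulfonic anhydride | Cc1ccc(cc1)S(=O)(=O)OC(=O)C[C@@](C)(CC=C)[C@H](O[Si](C)(C)C(C)(C)C)CC(=O)C(C)C | intermediate
14 | (1R,2R,3R,5R)-2-allyl-3-[(tert-butyldimethylsilyl)oxy]-2-methyl-5-(propan-2-yl)-6-oxabicyclo[3.2.0]heptan-7-one | O=C1O[C@@]2(C(C)C)C[C@@H](O[Si](C)(C)C(C)(C)C)[C@](C)(CC=C)[C@@H]12 | intermediate
15 | (1R,2S,3R,4R)-3-allyl-4-[(tert-butyldimethylsilyl)oxy]-2-(hydroxymethyl)-3-methyl-1-(propan-2-yl)cyclopentan-1-ol | OC[C@@H]1[C@@](C)(CC=C)[C@H](O[Si](C)(C)C(C)(C)C)C[C@@]1(O)C(C)C | intermediate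
16 | (1R,2R,3R,5R)-2-allyl-3-[(tert-butyldimethylsilyl)oxy]-5-hydroxy-2-methyl-5-(propan-2-yl)cyclopentane-1-carbaldehyde | O=C[C@@H]1[C@@](C)(CC=C)[C@H](O[Si](C)(C)C(C)(C)C)C[C@@]1(O)C(C)C | intermediate
17 | 2-methylallylmagnesium chloride | C=C(C)C[Mg]Cl | starting material
18 | 4-methoxybenzoyl chloride | COc1ccc(cc1)C(=O)Cl | starting material
19 | bis(chloromagnesium) alkoxide of the (6S)-methallyl adduct of 16 | C=C(C)C[C@H](O[Mg]Cl)[C@@H]1[C@@](C)(CC=C)[C@H](O[Si](C)(C)C(C)(C)C)C[C@@]1(O[Mg]Cl)C(C)C | intermediate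
20 | (1S)-1-[(1S,2R,3R,5R)-2-allyl-3-[(tert-butyldimethylsilyl)oxy]-5-hydroxy-2-methyl-5-(propan-2-yl)cyclopentyl]-3-methylbut-3-en-1-yl 4-methoxybenzoate | C=C(C)C[C@H](OC(=O)c1ccc(OC)cc1)[C@@H]2[C@@](C)(CC=C)[C@H](O[Si](C)(C)C(C)(C)C)C[C@@]2(O)C(C)C | intermediate
21 | (1R,3R,3aS,4S,8aR)-1-[(tert-butyldimethylsilyl)oxy]-3-hydroxy-6,8a-dimethyl-3-(propan-2-yl)-1,2,3,3a,4,5,8,8a-octahydroazulen-4-yl 4-methoxybenzoate | CC(C)(C)[Si](C)(C)O[C@@H]1C[C@@](O)(C(C)C)[C@@H]2[C@@H](OC(=O)c3ccc(OC)cc3)CC(C)=CC[C@]21C | intermediate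
22 | (1R,3R,3aS,4S,8aR)-1,3-dihydroxy-6,8a-dimethyl-3-(propan-2-yl)-1,2,3,3a,4,5,8,8a-octahydroazulen-4-yl 4-methoxybenzoate | O[C@@H]1C[C@@](O)(C(C)C)[C@@H]2[C@@H](OC(=O)c3ccc(OC)cc3)CC(C)=CC[C@]21C | intermediate
23 | angelic acid, (Z)-2-methylbut-2-enoic acid | C/C=C(/C)C(=O)O | starting material
24 | (Z)-2-methylbut-2-enoic 2,4,6-trichlorobenzoic anhydride | C/C=C(/C)C(=O)OC(=O)c1c(Cl)cc(Cl)cc1Cl | intermediate
25 | (1R,3R,3aS,4S,8aR)-3-hydroxy-4-[(4-methoxybenzoyl)oxy]-6,8a-dimethyl-3-(propan-2-yl)-1,2,3,3a,4,5,8,8a-octahydroazulen-1-yl (2Z)-2-methylbut-2-enoate | C/C=C(/C)C(=O)O[C@@H]1C[C@@](O)(C(C)C)[C@@H]2[C@@H](OC(=O)c3ccc(OC)cc3)CC(C)=CC[C@]21C | target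

**Total step count:** 11. **Longest linear sequence:** 11 (1 → 25).

**Steps most likely to fail**

Step 2 (the proposed new aldol–lactonisation).
- Risks: enamine Michael addition instead of 1,2-addition, resting of the catalyst as a 5-aminobutenolide, drift of the skipped diene into conjugation, and modest ee.
- The fallback sets out from 3 (and 4) and comes back at 7.
- MeI/K2CO3 in DMF alkylates the ring-opened carboxylate of 3 to methyl (2Z)-3-formylhexa-2,5-dienoate F1.
- Ketone 4 is converted with LDA/TMSCl into 3-methyl-2-(trimethylsilyloxy)but-1-ene F2.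
- SiCl4 and a catalytic chiral binaphthyldiamine-derived bisphosphoramide (the enantiomer that directs Re-face attack) promote a Lewis-base-activated Mukaiyama aldol. This reaction is known for α-substituted enals and for methyl ketone enol silanes and is strictly 1,2-selective. It gives methyl (2Z,4R)-4-hydroxy-7-methyl-6-oxo-3-(prop-2-en-1-yl)oct-2-enoate F3.
- F3 lactonises with a trace of TsOH to 7.

Step 3 (quaternary centre by cuprate addition to a β,γ-disubstituted butenolide).
- Risks: sluggish addition, and γ-deprotonation leading to loss of ee.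
- The fallback builds C1 by a radical ring closure instead. It sets out from 1 and 4 and comes back at 9, so it also bypasses step 2.
- Aldehyde 1 is α-methylenated (aq CH2O, pyrrolidine/propionic acid) to 2-methylidenepent-4-enal F4.
- The same SiCl4/bisphosphoramide aldol with the enol silane F2 gives (5R)-5-hydroxy-2-methyl-6-methylidenenon-8-en-3-one F5.
- Ethyl vinyl ether/NBS gives (5R)-5-(2-bromo-1-ethoxyethoxy)-2-methyl-6-methylidenenon-8-en-3-one F6.
- Bu3SnH/AIBN closes F6 by a Ueno–Stork 5-exo radical cyclisation. The radical left on the former methylidene carbon takes up hydrogen and becomes the C1 methyl group, trans to the side chain by the Beckwith chair model. The product is 1-[(2R,3R)-3-allyl-5-ethoxy-3-methyloxolan-2-yl]-3-methylbutan-2-one F7.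
- CrO3/H2SO4 in acetone oxidises the acetal F7 to lactone 9.

Step 5 (aldol-lactonisation onto a hindered isopropyl ketone from a neopentyl enolate).
- Risks: slow aldol, ketene dimerisation, and a mismatch between catalyst and substrate.
- The fallback closes ring A at the aldehyde level. It sets out from 12 and comes back at 16, skipping 14 and 15.
- EtSH/EDC/DMAP gives S-ethyl (3R,4R)-3-allyl-4-[(tert-butyldimethylsilyl)oxy]-3,7-dimethyl-6-oxooctanethioate F8.
- Et3SiH with Pd/C (Fukuyama reduction) gives (3R,4R)-3-allyl-4-[(tert-butyldimethylsilyl)oxy]-3,7-dimethyl-6-oxooctanal F9.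
- D-proline (30 mol %, DMSO, rt) effects the known 5-enolexo enamine aldol onto the ketone and gives 16.

**Further compounds**
F1 | step 2 | methyl (2Z)-3-formylhexa-2,5-dienoate | COC(=O)/C=C(/CC=C)C=O
F2 | step 2 | 3-methyl-2-(trimethylsilyloxy)but-1-ene | C=C(O[Si](C)(C)C)C(C)C
F3 | step 2 | methyl (2Z,4R)-4-hydroxy-7-methyl-6-oxo-3-(prop-2-en-1-yl)oct-2-enoate | COC(=O)/C=C(/CC=C)[C@H](O)CC(=O)C(C)C
F4 | step 3 | 2-methylidenepent-4-enal | C=CCC(=C)C=O
F5 | step 3 | (5R)-5-hydroxy-2-methyl-6-methylidenenon-8-en-3-one | C=CCC(=C)[C@H](O)CC(=O)C(C)C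
F6 | step 3 | (5R)-5-(2-bromo-1-ethoxyethoxy)-2-methyl-6-methylidenenon-8-en-3-one | C=CCC(=C)[C@H](OC(CBr)OCC)CC(=O)C(C)C
F7 | step 3 | 1-[(2R,3R)-3-allyl-5-ethoxy-3-methyloxolan-2-yl]-3-methylbutan-2-one | CCOC1C[C@@](C)(CC=C)[C@@H](CC(=O)C(C)C)O1
F8 | step 5 | S-ethyl (3R,4R)-3-allyl-4-[(tert-butyldimethylsilyl)oxy]-3,7-dimethyl-6-oxooctanethioate | CCSC(=O)C[C@@](C)(CC=C)[C@H](O[Si](C)(C)C(C)(C)C)CC(=O)C(C)C
F9 | step 5 | (3R,4R)-3-allyl-4-[(tert-butyldimethylsilyl)oxy]-3,7-dimethyl-6-oxooctanal | O=CC[C@@](C)(CC=C)[C@H](O[Si](C)(C)C(C)(C)C)CC(=O)C(C)C
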